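The readings are simulated with made-up constants; the scatter is artificial.

Look at what is still unconverted.

| flask | substrate | partner | protic impurity | free catalyst | temperature | remark | time |
|---|---|---|---|---|---|---|---|
| Friday's | 1.4 M | 1.5 equiv | 0.30 M | 0.2 mol% | 105 °C | run made earlier |  |
| Saturday's | 1 M | 1.5 equiv | 0.30 M | 0.3 mol% | 138 °C | run made earlier |  |
| summer | 1.0 M | 1.50 equiv | 0.300 M | 0.2 mol% | 130 °C |  | 8.0 h |
| noon | 1.0 M | 1.50 equiv | 0.300 M | 0.2 mol% | 150 °C |  | 8.0 h |
| spring | 1.0 M | 1.50 equiv | 0.300 M | 0.2 mol% | 90 °C |  | 8.0 h |
| dawn | 1.0 M | 1.50 equiv | 0.300 M | 0.2 mol% | 110 °C |  | 8.0 h |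

| run | time / h | open intermediate / % | target / % | substrate / % |
|---|---|---|---|---|
| Friday's | 1.50 | 21.0 | 10.1 | 69.1 |
| Friday's | 5.00 | 18.4 | 40.8 | 40.4 |
| Friday's | 10.0 | 10.2 | 68.3 | 21.3 |
| Friday's | 20.0 | 3.7 | 90.0 | 6.0 |
| Saturday's | 0.500 | 21.8 | 23.2 | 54.6 |
| Saturday's | 1.33 | 13.2 | 61.2 | 25.7 |
| Saturday's | 3.00 | 3.5 | 90.1 | 5.8 |
| Saturday's | 6.00 | 0.5 | 99.1 | 0.5 |

(standard deviation of a reading: 0.3 percentage points)

1. the flask that comes out highest in amount of open intermediate, in percent of the substrate charged, or "all alike" when all lie within 1.5 percentage points (summer / noon / spring / dawn / all alike)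
2. open intermediate at the end, in percent of the substrate charged, summer
3. open intermediate at the end, in percent of the substrate charged, noon
4. open intermediate at the end, in percent of the substrate charged, spring
5. open intermediate at the end, in percent of the substrate charged, dawn

- the earlier runs were read with a standard deviation of 0.3 percentage points
- reactions considered so far: partner + catalyst intermediate -> free catalyst + target; free catalyst + open intermediate <-> catalyst intermediate; partner + protic impurity -> quenched reagent; substrate + free catalyst <-> free catalyst + open intermediate

Two of us read these runs differently. I hold that open intermediate is a steady share of the unconverted material, meaning substrate plus open intermediate, and that this material falls on one clock. Friday's last reading gives a share of 38.1%, and Saturday's third gives 37.6%.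

For the clock I replace the curve by its mean. Friday's last reading gives 41.7 /M/h and Saturday's third gives 264 /M/h for the mean clearing rate, the natural log of charged over unconverted, per hour and per unit of catalyst concentration. Between the two temperatures that makes an activation energy of 72.3 kJ/mol.

The mean has an error, and I checked it. Saturday's first reading gives 179 /M/h, slower than the mean, with a share of 28.5%. So Saturday's run read below its later share while most of its material was still unconverted.

Carried to the new catalyst concentration and 8.0 h, my reckoning puts open intermediate at 2.35% in summer, 0.0172% in noon and 15.3% in dawn. Spring lands between 22.0% and 29.1%, so in my reckoning spring stands highest.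

My colleague counts partner instead. After the protic impurity has taken its share, partner exceeds what the substrate needs by 0.200 M, the same margin as on Saturday. So my colleague expects noon to stall near Saturday's last reading of 0.5%, far above my figure.

The forecast names spring and gives 3.7%, 0.05%, 28% and 16% for summer, noon, spring and dawn, on the ground that “open intermediate tracks about 35–38% of unconverted material”.

The flasks give 2.78% in summer, 0.0148% in noon, 24.3% in spring and 15.7% in dawn, with spring highest.

    partner + catalyst intermediate → free catalyst + target (k = 4.50 /M/min, Ea = 69.0 kJ/mol)
    free catalyst + open intermediate ⇌ catalyst intermediate (K = 2.20 /M, k = 5.60 /M/min, Ea = 61.0 kJ/mol, ΔH = 42.0 kJ/mol)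
    partner + protic impurity → quenched reagent (k = 0.0120 /M/min, Ea = 79.0 kJ/mol)
    substrate + free catalyst ⇌ free catalyst + open intermediate (K = 0.920, k = 2.60 /M/min, Ea = 59.0 kJ/mol, ΔH = 20.0 kJ/mol)
    (constants at 110 °C)

The clearing rate also carries to noon read at 2.0 h: it gives 5.50%, and that flask holds 6.21%. At noon's end, the half-life of open intermediate by its forward step onto free catalyst is 0.17 h, shorter than the 8.0 h run. There 0.0148% of open intermediate stands beside 0.0210% of substrate. The partner count has its region in a flask like noon with 0.25 M of substrate, the same equivalents and loading, where partner is the limiting reagent: 0.828% of its charge remains, and open intermediate stands at 38.4%.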